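## The problem

4-O-Demethylplanaic acid (17) is a depside made of two identical 2-methoxy-4-oxy-6-pentylbenzoyl units. The carboxyl of ring A acylates the C4 oxygen of ring B, and the carboxyl of ring B is free. The molecule has no stereocentres, so the task is one of substitution pattern and chemoselectivity. On each ring the C2 oxygen is methylated and the C4 oxygen is not, so the two oxygens must be told apart, either by the way the ring is built or by selective alkylation later. The aryl ester between the rings is an activated ester and will not survive hydroxide, alkoxide or strong nucleophiles. Every ester hydrolysis must therefore come before the coupling, and the last deprotection must be neutral. Both carboxyls lie between two ortho substituents, which makes them slow to esterify and to hydrolyse, and 2,4-dioxygenated benzoic acids lose CO2 on heating or in strong acid. Because the rings are identical, one building block in two protected forms should serve for both. In that block the contiguous atoms C5 (H), C6 (pentyl), C1 (carboxyl) and C2 (methoxy) carry the substituents of C3, C4, C5 and C6 of a 6-methoxy-4-pentyl-2-pyrone-5-carboxylate. The remaining atoms C3 (H) and C4 (oxygen) are the two carbons of an ynol ether, so the arene can be reached from a pyrone by cycloaddition and loss of CO2.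

## Retrosynthesis

**17 from 16.** The two O–benzyl bonds of 16 are cut, the ether on ring A and the ester on ring B. Hydrogenolysis is neutral and leaves the depside ester alone, which methyl or silyl protection of the ring B carboxyl would not allow. The forward step only asks that the aryl ester and the arenes resist hydrogen over palladium.

**16 from 13 and 15.** The cut is the acyl–oxygen bond of the depside, giving the 4-O-benzyl acid 13 and the phenol 15 with its carboxyl masked as a benzyl ester. This is preferred to building ring A onto an ester of ring B, because it lets one arene synthesis supply both halves. The forward reaction must acylate a moderately nucleophilic phenol with an acid flanked by two ortho groups. An aroyl cation generated from a mixed anhydride suits such an electron-rich acid.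

**15 from 14, and 14 from 13.** Ring B is taken from the same acid 13. Removal of the benzyl ether gives the hydroxy acid 14, and alkylation of its carboxylate alone gives 15. Hydrolysing a 4-hydroxy ester directly would mean attacking an ester deactivated by a para phenoxide, so the detour through 13 is the safer path. It asks only that the carboxylate of 14 be alkylated in preference to the phenol.

**13 from 12, and 12 from 10.** The methyl ester is hydrolysed while the ring is still a monomer, and the silyl ether of 10 is exchanged for a benzyl ether through the phenolate 11. The silyl group would not survive the hydrolysis, and benzyl is the group that the final hydrogenolysis removes.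

**10 from 4 and 8.** The ring bonds C2–C3 and C4–C5 are cut, giving the pyrone 4 and the siloxyalkyne 8; the bridged lactone 9 lies between them and 10. An olivetol-type arene would need a carboxylation and a selective O-alkylation to differentiate two similar phenols. Here the methoxy group comes from the pyrone and the silyloxy group from the alkyne, so the two oxygens differ by origin. Both precursors are small and achiral. The forward reaction must be regioselective, with the silyloxy group para to the ester, and must end in decarboxylative aromatisation.

**4 from 3, and 3 from 1 and 2.** The lactone C–O bond of 4 is cut to give the triester 3. Then the bond between the malonate carbon and C3 of the ynoate is cut to give dimethyl malonate (1) and methyl oct-2-ynoate (2). Both ester groups and the methoxy group of 4 come from 1, and the pentyl group and the lactone carbonyl from 2. The closure must go through the malonate enol oxygen onto the unsaturated ester, not in the opposite sense.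

**8 from 5 and 6.** The O–Si bond is cut to give the ynolate 7, which comes from ethyl dibromoacetate (5); the silyl group comes from chlorotriisopropylsilane (6). A silyl ynol ether is chosen over an alkyl one because alkyl ynol ethers with β-hydrogens or benzylic groups rearrange to ketenes on warming, and because the silyl group can later be removed under mild conditions.

## Roads not taken

**Alternative 1:** The ring is cut at C3–C4 at the cyclohexenone level. An acyclic β-methoxy enoate diester A2 would be deprotonated at its γ-methyl group, and the dienolate would attack the remote ester in a vinylogous Dieckmann closure to give the 3-methoxycyclohexenone A1 (racemic). Dehydrogenation would then give the free phenol whose cesium salt is 11.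
- Merits: the two oxygens are differentiated from the start, as vinylogous ester and ketone. The 4-hydroxyl appears unprotected. The reagents are cheap and no sensitive alkyne is needed.
- Weak points: A2 needs a conjugate addition followed by a selective O-methylation of a β-keto ester, where C-methylation competes. In the closure the α-CH2 of the saturated ester is about as acidic as the γ-methyl, so retro-Michael and intermolecular Claisen reactions compete. A1 is one oxidation level below the arene, and the dehydrogenating agent may halogenate or over-oxidise the electron-rich product.
- Comparison: to the phenol stage this road is about as long as the chosen one, perhaps a step shorter since there is no second partner to make. Against that, the chosen plan delivers the arene at the right oxidation level in one bimolecular step and fixes the pattern by the polarity of a cycloaddition.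

**Alternative 2:** Ring A is cut at C1–C6. The 3,5,7-trioxododecanoate ester A4 of the ring B phenol would undergo intramolecular aldol condensation and aromatise to the depside A3, whose ring A is a 2,4-diol.
- Merits: the depside bond exists before ring A does, so the acylation by a hindered acid is avoided. The route is convergent and follows the biosynthesis.
- Weak points: the aryl ester of A4 is a good leaving group. The triketo chain can lactonise to a 4-hydroxy-2-pyrone or close by C-acylation, either way expelling the ring B phenoxide. A3 then needs methylation of the chelated, less reactive 2-hydroxyl in the presence of the 4-hydroxyl, which means protection, methylation and deprotection on a base-sensitive depside. Ring B must still be made another way.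
- Comparison: on paper ring A costs fewer operations. The chosen plan sets against this that one building block serves both rings and that the oxygens are differentiated before the sensitive ester exists.

**Alternative 3:** The C6–pentyl and C1–carboxyl bonds are cut on an intact arene. The iodoaryl sulfonate A6 would give the aryne A7. A pentyl Grignard reagent would add at the carbon remote from the methoxy group, and the arylmagnesium so formed, flanked by methoxy, would be trapped by carbon dioxide to give A5, which is the same compound as 13.
- Merits: three components are joined in one flask with no ring construction, and the oxygens are already differentiated in the phenol from which A6 derives. This road reaches 13 in clearly fewer steps than the six the chosen plan needs, and is more convergent.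
- Weak points: regiocontrol rests on the inductive effect of one methoxy group. Addition of a primary alkyl Grignard reagent to an aryne competes with β-hydride transfer, with addition of the alkyl group of the exchange reagent, and with capture of the aryne by the arylmagnesium product. A6 also needs a regioselective iodination.
- Comparison: Alternative 3 is shorter. The chosen plan sets against it a substitution pattern that follows from the polarity of a cycloaddition, with no organometallic chemoselectivity to manage, and cheap acyclic starting materials.

Key step: step 4

Remark on the chemistry: 3 is drawn as one double-bond tautomer without defined geometry, because its isomers interconvert under the conditions of step 2 and converge on 4. The bridged lactone 9 is racemic, and its two bridgehead centres are lost on aromatisation.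

## Route

Step 1
Reactants: 1 dimethyl malonate; 2 methyl oct-2-ynoate
Product: 3 trimethyl 2-pentylprop-1-ene-1,3,3-tricarboxylate (mixture of alkene isomers)
Conditions: NaH (1.05 equiv), THF, 0 °C; then 2, 0 → 50 °C; AcOH quench
Reagents that add atoms: none
Why: Michael addition of sodiomalonate to C3 of the ynoate gives a delocalised triester anion that is protonated on work-up. Stoichiometric base in an aprotic solvent avoids competing addition of methoxide to the alkyne.

Step 2
Reactants: 3 trimethyl 2-pentylprop-1-ene-1,3,3-tricarboxylate
Product: 4 methyl 2-methoxy-6-oxo-4-pentyl-6H-pyran-3-carboxylate
Conditions: neat, 190 °C, N2 sweep with removal of MeOH; then short-path distillation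
Reagents that add atoms: none
Why: Thermal lactonisation with loss of methanol is the classical route from propene-1,3,3-tricarboxylates to 6-alkoxy-2-pyrone-5-carboxylates; the enol oxygen of the acidic malonate terminus adds to the cis unsaturated ester carbonyl. The alkene isomers equilibrate through the tautomer, and removal of methanol drives the closure.

Step 3
Reactants: 5 ethyl dibromoacetate; 6 chlorotriisopropylsilane
Product: 8 (ethynyloxy)triisopropylsilane, via lithium ethynolate 7 (not isolated)
Conditions: t-BuLi (4 equiv), THF, −78 → 0 °C; then 6, −78 °C → rt
Reagents that add atoms: none
Why: Two bromine–lithium exchanges turn the dibromo ester into a lithiated ester enolate that expels LiOEt to give the ynolate, the known ynolate synthesis from α,α-dibromo esters. The bulky silyl chloride silylates the ynolate on oxygen to give the ynol silyl ether and not the silylketene.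

Step 4
Reactants: 4 methyl 2-methoxy-6-oxo-4-pentyl-6H-pyran-3-carboxylate; 8 (ethynyloxy)triisopropylsilane
Product: 10 methyl 2-methoxy-6-pentyl-4-[(triisopropylsilyl)oxy]benzoate, via bridged lactone 9 (not isolated)
Conditions: 8 (2 equiv), toluene, 110 °C, sealed tube
Reagents that add atoms: none
Why: Inverse-electron-demand Diels–Alder reaction followed by retro-[4+2] loss of CO2: the nucleophilic CH carbon of 8 bonds to pyrone C6, the acetal-type carbon β to the 5-ester, and the silyloxy-bearing carbon bonds to C3, so that arene bonds C2–C3 and C4–C5 form. The closest known reactions are the cycloadditions of 2-pyrone-5-carboxylates with ynamines, alkoxyalkynes and ketene acetals, which give para-heteroatom-substituted benzoates after CO2 extrusion. The carbocycle is closed by intermolecular [4+2] cycloaddition, the two σ-bonds probably forming asynchronously with C6 first, to give the 2-oxabicyclo[2.2.2]octadienone 9; cycloreversion then removes the lactone bridge and leaves the benzene ring. The two bridgehead centres of 9 form as a racemate and vanish on aromatisation, so no stereocontrol is needed. The step needs regiochemistry, silyloxy para and not ortho to the ester, and polarity matching secures it: the 5-ester and the lactone carbonyl make C6 the electrophilic terminus of the diene, and the β-carbon of the ynol ether is the nucleophilic terminus of the alkyne. It also needs [4+2] to win over [2+2] addition to the enoate, which the ring-locked cisoid diene and the irreversible loss of CO2 favour. The 6-methoxy group makes the diene less electron-poor than a simple coumalate, hence the heating and the excess of 8, and the bulky silyl group slows the 1,3-silyl shift to a silylketene.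

Step 5
Reactants: 10 methyl 2-methoxy-6-pentyl-4-[(triisopropylsilyl)oxy]benzoate
Product: 12 methyl 4-(benzyloxy)-2-methoxy-6-pentylbenzoate, via cesium phenolate 11 (not isolated)
Conditions: CsF (2 equiv), BnBr (1.5 equiv), DMF, rt
Reagents that add atoms: benzyl bromide, BrCc1ccccc1
Why: Fluoride cleaves the aryl O–Si bond and the phenolate is benzylated in the same flask (Williamson ether synthesis). The hindered methyl ester and the methyl ether are inert.

Step 6
Reactants: 12 methyl 4-(benzyloxy)-2-methoxy-6-pentylbenzoate
Product: 13 4-(benzyloxy)-2-methoxy-6-pentylbenzoic acid
Conditions: KOH (10 equiv), DMSO–H2O 4:1, 90 °C; then 1 M HCl, 0 °C, to pH 3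
Reagents that add atoms: potassium hydroxide, [K+].[OH-]
Why: Saponification of a di-ortho-substituted benzoate needs poorly solvated hydroxide in aqueous DMSO. The benzyl and methyl ethers are stable to base, and cold, mild acidification avoids decarboxylation.

Step 7
Reactants: 13 4-(benzyloxy)-2-methoxy-6-pentylbenzoic acid
Product: 14 4-hydroxy-2-methoxy-6-pentylbenzoic acid
Conditions: H2 (1 atm), Pd/C (10% Pd), EtOAc, rt
Reagents that add atoms: none
Why: Hydrogenolysis of the benzyl ether under neutral conditions at room temperature frees the phenol without stressing the decarboxylation-prone acid, which is used directly.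

Step 8
Reactants: 14 4-hydroxy-2-methoxy-6-pentylbenzoic acid
Product: 15 benzyl 4-hydroxy-2-methoxy-6-pentylbenzoate
Conditions: BnBr (1.05 equiv), KHCO3, DMF, rt
Reagents that add atoms: benzyl bromide, BrCc1ccccc1
Why: Bicarbonate deprotonates only the carboxylic acid, so SN2 alkylation occurs at the carboxylate and the phenol stays free. This is the standard selective esterification of hydroxybenzoic acids.

Step 9
Reactants: 13 4-(benzyloxy)-2-methoxy-6-pentylbenzoic acid; 15 benzyl 4-hydroxy-2-methoxy-6-pentylbenzoate
Product: 16 benzyl 4-{[4-(benzyloxy)-2-methoxy-6-pentylbenzoyl]oxy}-2-methoxy-6-pentylbenzoate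
Conditions: (CF3CO)2O (2 equiv), toluene, rt
Reagents that add atoms: none
Why: The mixed trifluoroacetic anhydride of an electron-rich, di-ortho-substituted acid ionises readily to the aroyl cation, which acylates the phenol oxygen. This is the established way to make depsides from hindered acids.

Step 10
Reactants: 16 benzyl 4-{[4-(benzyloxy)-2-methoxy-6-pentylbenzoyl]oxy}-2-methoxy-6-pentylbenzoate
Product: 17 4-O-demethylplanaic acid
Conditions: H2 (1 atm), Pd/C (10% Pd), EtOAc, rt
Reagents that add atoms: none
Why: Hydrogenolysis removes the benzyl ether and the benzyl ester together under neutral conditions. The aryl ester and the methyl ethers are untouched.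

## Compound list

1 | dimethyl malonate | COC(=O)CC(=O)OC | starting material
2 | methyl oct-2-ynoate | CCCCCC#CC(=O)OC | starting material
3 | trimethyl 2-pentylprop-1-ene-1,3,3-tricarboxylate (mixture of alkene isomers) | CCCCCC(=CC(=O)OC)C(C(=O)OC)C(=O)OC | intermediate
4 | methyl 2-methoxy-6-oxo-4-pentyl-6H-pyran-3-carboxylate | CCCCCC1=CC(=O)OC(OC)=C1C(=O)OC | intermediate
5 | ethyl dibromoacetate | CCOC(=O)C(Br)Br | starting material
6 | chlorotriisopropylsilane | CC(C)[Si](Cl)(C(C)C)C(C)C | starting material
7 | lithium ethynolate | [Li+].[O-]C#C | intermediate
8 | (ethynyloxy)triisopropylsilane | C#CO[Si](C(C)C)(C(C)C)C(C)C | intermediate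
9 | methyl 1-methoxy-3-oxo-5-pentyl-8-[(triisopropylsilyl)oxy]-2-oxabicyclo[2.2.2]octa-5,7-diene-6-carboxylate (racemic bridged lactone) | CCCCCC1=C(C(=O)OC)C2(OC)C=C(O[Si](C(C)C)(C(C)C)C(C)C)C1C(=O)O2 | intermediate
10 | methyl 2-methoxy-6-pentyl-4-[(triisopropylsilyl)oxy]benzoate | CCCCCc1cc(O[Si](C(C)C)(C(C)C)C(C)C)cc(OC)c1C(=O)OC | intermediate
11 | cesium 3-methoxy-4-(methoxycarbonyl)-5-pentylphenolate | CCCCCc1cc([O-])cc(OC)c1C(=O)OC.[Cs+] | intermediate
12 | methyl 4-(benzyloxy)-2-methoxy-6-pentylbenzoate | CCCCCc1cc(OCc2ccccc2)cc(OC)c1C(=O)OC | intermediate
13 | 4-(benzyloxy)-2-methoxy-6-pentylbenzoic acid | CCCCCc1cc(OCc2ccccc2)cc(OC)c1C(=O)O | intermediate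
14 | 4-hydroxy-2-methoxy-6-pentylbenzoic acid | CCCCCc1cc(O)cc(OC)c1C(=O)O | intermediate
15 | benzyl 4-hydroxy-2-methoxy-6-pentylbenzoate | CCCCCc1cc(O)cc(OC)c1C(=O)OCc1ccccc1 | intermediate
16 | benzyl 4-{[4-(benzyloxy)-2-methoxy-6-pentylbenzoyl]oxy}-2-methoxy-6-pentylbenzoate | CCCCCc1cc(OC(=O)c2c(CCCCC)cc(OCc3ccccc3)cc2OC)cc(OC)c1C(=O)OCc1ccccc1 | intermediate
17 | 4-O-demethylplanaic acid, 4-[(4-hydroxy-2-methoxy-6-pentylbenzoyl)oxy]-2-methoxy-6-pentylbenzoic acid | CCCCCc1cc(OC(=O)c2c(CCCCC)cc(O)cc2OC)cc(OC)c1C(=O)O | target

## Step count and risks

Total steps: 10. Longest linear sequence: 9 steps (steps 1, 2, 4, 5, 6, 7, 8, 9, 10, from dimethyl malonate). The siloxyalkyne (step 3) joins at step 4.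

**Step 4 (key step).** The 6-methoxy group donates into the diene, so the cycloaddition may be slow. At the temperature then needed, the siloxyalkyne may rearrange to a silylketene or add in [2+2] fashion to the C3–C4 enoate, and a stepwise pathway could erode the regiochemistry. Fallback: the ring is built by condensation instead of cycloaddition, setting out from 1 and coming back at 12. Michael addition of 1 to (E)-non-3-en-2-one with NaOMe in MeOH, followed in the same flask by Claisen closure, gives methyl 2-hydroxy-4-oxo-6-pentylcyclohex-2-ene-1-carboxylate F1 (racemic). Aromatisation with Br2 in DMF gives methyl 2,4-dihydroxy-6-pentylbenzoate F2. Benzylation of the non-chelated 4-hydroxyl (BnBr, K2CO3, acetone) gives methyl 4-(benzyloxy)-2-hydroxy-6-pentylbenzoate F3, and methylation of the chelated 2-hydroxyl (MeI, K2CO3, DMF) gives 12. The price is that the two oxygens are then told apart by selective alkylation and no longer by origin.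

**Step 3.** Deprotonation of the acidic C–H of 5 may compete with bromine–lithium exchange. The terminal ynolate may be lithiated further, and silylation may occur at carbon to give a silylketene. The product is also small enough to be lost on concentration. Fallback: the alkyne is dispensed with, setting out from 4 and coming back at 12. The ketene acetal 1,1-bis(trimethylsilyloxy)ethene F4, made from trimethylsilyl acetate with LDA and Me3SiCl, is heated with 4 in toluene. Cycloaddition in the same orientation, loss of CO2 and elimination of trimethylsilanol give the aryl silyl ether, which mild methanolysis (K2CO3, MeOH) converts into methyl 4-hydroxy-2-methoxy-6-pentylbenzoate F5. Benzylation (BnBr, K2CO3, DMF) then gives 12.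

**Step 2.** Lactonisation could occur in the other sense, through the oxygen of the unsaturated ester onto a malonate ester, giving the isomeric 3-carboxylate, or it could stop short because the closure is reversible. Fallback: the unsaturated terminus is made the only possible acyl donor, setting out from 1 and coming back at 4. tert-Butyl oct-2-ynoate F6 (from hept-1-yne, n-BuLi and Boc2O) takes up sodiomalonate from 1 to give 1-tert-butyl 3,3-dimethyl 2-pentylprop-1-ene-1,3,3-tricarboxylate F7. Trifluoroacetic acid cleaves the tert-butyl ester to 5-methoxy-4-(methoxycarbonyl)-5-oxo-3-pentylpent-2-enoic acid F8. Dehydrative closure with Ac2O, through the mixed anhydride and the malonate enol oxygen, gives 4.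

**Step 9.** The aroyl cation may acylate the electron-rich ring of 15 at carbon (Friedel–Crafts) instead of at oxygen, and the trifluoroacetic acid formed may start to cleave the benzyl ether. Fallback: acylation under basic conditions, setting out from 13 and coming back at 16. Oxalyl chloride with catalytic DMF converts 13 into 4-(benzyloxy)-2-methoxy-6-pentylbenzoyl chloride F9, which is added to the sodium phenolate of 15 (NaH, THF) to give 16.

**Step 6.** Hydrolysis of the di-ortho-substituted ester may stall, and forcing it or acidifying carelessly may cause decarboxylation. Fallback: cleavage at the methyl carbon instead of the acyl carbon, setting out from 12 and coming back at 13. Lithium propane-1-thiolate in HMPA at room temperature demethylates the ester by SN2 attack without touching the aryl ethers at that temperature.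

## Further compounds

F1 | step 4 | methyl 2-hydroxy-4-oxo-6-pentylcyclohex-2-ene-1-carboxylate (racemic) | CCCCCC1CC(=O)C=C(O)C1C(=O)OC
F2 | step 4 | methyl 2,4-dihydroxy-6-pentylbenzoate | CCCCCc1cc(O)cc(O)c1C(=O)OC
F3 | step 4 | methyl 4-(benzyloxy)-2-hydroxy-6-pentylbenzoate | CCCCCc1cc(OCc2ccccc2)cc(O)c1C(=O)OC
F4 | step 3 | 1,1-bis(trimethylsilyloxy)ethene | C=C(O[Si](C)(C)C)O[Si](C)(C)C
F5 | step 3 | methyl 4-hydroxy-2-methoxy-6-pentylbenzoate | CCCCCc1cc(O)cc(OC)c1C(=O)OC
F6 | step 2 | tert-butyl oct-2-ynoate | CCCCCC#CC(=O)OC(C)(C)C
F7 | step 2 | 1-tert-butyl 3,3-dimethyl 2-pentylprop-1-ene-1,3,3-tricarboxylate (mixture of alkene isomers) | CCCCCC(=CC(=O)OC(C)(C)C)C(C(=O)OC)C(=O)OC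
F8 | step 2 | 5-methoxy-4-(methoxycarbonyl)-5-oxo-3-pentylpent-2-enoic acid | CCCCCC(=CC(=O)O)C(C(=O)OC)C(=O)OC
F9 | step 9 | 4-(benzyloxy)-2-methoxy-6-pentylbenzoyl chloride | CCCCCc1cc(OCc2ccccc2)cc(OC)c1C(=O)Cl
F0 | step 6 | none | none
A1 | alternative 1 | methyl 2-methoxy-4-oxo-6-pentylcyclohex-2-ene-1-carboxylate (racemic) | CCCCCC1CC(=O)C=C(OC)C1C(=O)OC
A2 | alternative 1 | dimethyl 2-(1-methoxyethylidene)-3-pentylpentanedioate | COC(=O)CC(CCCCC)C(C(=O)OC)=C(C)OC
A3 | alternative 2 | benzyl 4-[(2,4-dihydroxy-6-pentylbenzoyl)oxy]-2-methoxy-6-pentylbenzoate | CCCCCc1cc(OC(=O)c2c(CCCCC)cc(O)cc2O)cc(OC)c1C(=O)OCc1ccccc1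
A4 | alternative 2 | benzyl 2-methoxy-6-pentyl-4-[(3,5,7-trioxododecanoyl)oxy]benzoate | CCCCCC(=O)CC(=O)CC(=O)CC(=O)Oc1cc(CCCCC)c(C(=O)OCc2ccccc2)c(OC)c1
A5 | alternative 3 | 4-(benzyloxy)-2-methoxy-6-pentylbenzoic acid | CCCCCc1cc(OCc2ccccc2)cc(OC)c1C(=O)O
A6 | alternative 3 | 4-(benzyloxy)-2-iodo-6-methoxyphenyl 4-chlorobenzenesulfonate | COc1cc(OCc2ccccc2)cc(I)c1OS(=O)(=O)c1ccc(Cl)cc1
A7 | alternative 3 | 5-(benzyloxy)-3-methoxybenzyne | COC1=CC(OCc2ccccc2)=CC#C1
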